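Retrosynthesis: the target is traced back through its C11=C12 dehydro compound and its C6/C8 esters; the ring is then cut at C7–C8 to an open-chain C8 aldehyde carrying a C12 allylic bromide; C6–C7 is cut to a vinyl iodide (C7, C11–C13) and an epoxy aldehyde; C8–C9 (methylenation) and the oxirane lead back to neryl acetate.
Enabling feature: in the ten-membered carbocycle the C8 carbinol sits next to C7, whose isopropyl group is a hydrogenated isopropenyl group, so C8(O)–C7–C11(=C12) is a homoallylic alcohol, the retron of a carbonyl allylation with allylic transposition.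
Forward: neryl acetate → C8 added as a diene terminus → oxirane (made first) → union with the vinyllithium → hydroboration, bromide, aldehyde → the ten-membered ring is closed last at C7–C8 by an intramolecular Nozaki–Hiyama allylation → benzoate, acetate, hydrogenation.
Stereochemistry: C4/C5 from Sharpless epoxidation of the Z-allylic alcohol; C6 from Felkin–Anh addition to the epoxy aldehyde; C7 and C8 together in the chair transition state of the ring closure (anti), with the face set by C6; alkene geometries from nerol (Z), SeO2 oxidation (E) and carboalumination (E).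
Key step: step 14

Remark: the SMILES defines a cis-4,5-oxirane (C3 and C6 on the same side), hence the nerol series; locants from compound 13 on are those of the target skeleton (ring C1–C10, C1=C10 alkene, C4–C5 oxirane, oxygen at C6 and C8, C7 carries C11 with C12 and C13, C14 on C10, C15 on C4), and open-chain intermediates are named as 7,8-seco compounds with these locants.

Step 1
Reactants: 1 neryl acetate
Product: 3 (2Z,6E)-3,7-dimethyl-8-oxoocta-2,6-dien-1-yl acetate, via allylic alcohol 2 (not isolated)
Conditions: SeO2 (0.3 equiv), t-BuOOH, salicylic acid (cat.), CH2Cl2, 23 °C; then MnO2, CH2Cl2, 23 °C on the crude mixture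
Reagents that add atoms: tert-butyl hydroperoxide CC(C)(C)OO; selenium dioxide O=[Se]=O (catalytic oxygen carrier)
Why: Riley-type allylic oxidation with catalytic SeO2 (ene reaction, then [2,3]-shift) attacks the E-methyl group of the electron-rich 6,7-alkene remote from the acetate, and MnO2 oxidation of the crude allylic alcohol should converge the mixture on the E-enal, which fixes the later C1=C10 geometry.

Step 2
Reactants: 3 (2Z,6E)-3,7-dimethyl-8-oxoocta-2,6-dien-1-yl acetate
Product: 4 (2Z,6E)-3,7-dimethylnona-2,6,8-trien-1-yl acetate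
Conditions: Ph3PCH3Br, KN(SiMe3)2, THF, 0 °C; then 3, −78 → 0 °C
Reagents that add atoms: methyltriphenylphosphonium bromide C[P+](c1ccccc1)(c1ccccc1)c1ccccc1.[Br-]
Why: Wittig methylenation of the enal is much faster than attack on the acetate at low temperature and adds C8 as the terminus of a 1,3-diene that serves as a latent homoallylic alcohol.

Step 3
Reactants: 4 (2Z,6E)-3,7-dimethylnona-2,6,8-trien-1-yl acetate
Product: 5 (2Z,6E)-3,7-dimethylnona-2,6,8-trien-1-ol
Conditions: K2CO3 (0.2 equiv), MeOH, 0 → 23 °C
Reagents that add atoms: none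
Why: Base-catalysed transesterification frees the Z-allylic alcohol that directs the epoxidation and leaves the triene untouched.

Step 4
Reactants: 5 (2Z,6E)-3,7-dimethylnona-2,6,8-trien-1-ol
Product: 6 [(2R,3S)-3-methyl-3-[(3E)-4-methylhexa-3,5-dien-1-yl]oxiran-2-yl]methanol
Conditions: Ti(OiPr)4 (10 mol %), D-(−)-diethyl tartrate (12 mol %), t-BuOOH, 4 Å molecular sieves, CH2Cl2, −20 °C
Reagents that add atoms: tert-butyl hydroperoxide CC(C)(C)OO
Why: Sharpless asymmetric epoxidation is confined to the allylic-alcohol alkene, and D-(−)-diethyl tartrate delivers oxygen to the face that gives the (2R,3S)-oxirane from a Z-alkene (the mirror image of the (2S,3R)-epoxide formed from nerol with the L-tartrate), which sets C4 (S), C5 (R) and the cis relation of C3 and C6.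

Step 5
Reactants: 6 [(2R,3S)-3-methyl-3-[(3E)-4-methylhexa-3,5-dien-1-yl]oxiran-2-yl]methanol
Product: 7 (2S,3S)-3-methyl-3-[(3E)-4-methylhexa-3,5-dien-1-yl]oxirane-2-carbaldehyde
Conditions: Dess–Martin periodinane, pyridine, CH2Cl2, 0 → 23 °C
Reagents that add atoms: none
Why: Dess–Martin oxidation under pyridine buffering should give the epoxy aldehyde without epimerisation (the oxirane C–H is not enolised) and without touching the diene; the descriptor at the oxirane CH changes by priority only.

Step 6
Reactants: 8 prop-2-yn-1-ol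
Product: 10 (E)-3-iodo-2-methylprop-2-en-1-ol, via alkenylalane 9 (not isolated)
Conditions: Me3Al (3 equiv), Cp2ZrCl2 (0.25 equiv), CH2Cl2, 0 → 23 °C; then I2, THF, −30 → 0 °C
Reagents that add atoms: trimethylaluminium C[Al](C)C; iodine II
Why: Negishi zirconium-catalysed carboalumination adds methyl and aluminium syn across the alkyne with aluminium at the terminus, and iodinolysis with retention gives the E-vinyl iodide, which fixes the E geometry of the C7=C11 alkene used in the ring closure.

Step 7
Reactants: 10 (E)-3-iodo-2-methylprop-2-en-1-ol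
Product: 11 1-{[(2E)-3-iodo-2-methylprop-2-en-1-yl]oxymethyl}-4-methoxybenzene
Conditions: NaH, 4-methoxybenzyl chloride, Bu4NI (cat.), THF–DMF, 0 → 23 °C
Reagents that add atoms: 4-methoxybenzyl chloride COc1ccc(CCl)cc1
Why: Williamson etherification masks the allylic hydroxyl as a 4-methoxybenzyl ether that tolerates t-BuLi and is later removed under neutral oxidative conditions.

Step 8
Reactants: 11 1-{[(2E)-3-iodo-2-methylprop-2-en-1-yl]oxymethyl}-4-methoxybenzene; 7 (2S,3S)-3-methyl-3-[(3E)-4-methylhexa-3,5-dien-1-yl]oxirane-2-carbaldehyde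
Product: 13 (4S,5R,6R)-4,5-epoxy-12-(4-methoxybenzyloxy)-7,8-secogermacra-1(10)E,7(11)E,8-trien-6-ol, via vinyllithium 12 (not isolated)
Conditions: 11, t-BuLi (2.1 equiv), Et2O, −78 °C; then 7, Et2O, −78 °C
Reagents that add atoms: none
Why: Iodine–lithium exchange with retention of the E geometry gives vinyllithium 12, whose 1,2-addition should follow the Felkin–Anh mode (oxirane C–O bond anti to the nucleophile, approach past the oxirane hydrogen), the mode that dominates for epoxy aldehydes with a cis substituent on the oxirane, and so set C6 as R (anti epoxy alcohol).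

Step 9
Reactants: 13 (4S,5R,6R)-4,5-epoxy-12-(4-methoxybenzyloxy)-7,8-secogermacra-1(10)E,7(11)E,8-trien-6-ol
Product: 14 6-O-triethylsilyl ether of 13, (4S,5R,6R)-4,5-epoxy-12-(4-methoxybenzyloxy)-6-(triethylsilyloxy)-7,8-secogermacra-1(10)E,7(11)E,8-triene
Conditions: Et3SiCl, imidazole, DMAP (cat.), CH2Cl2, 0 °C
Reagents that add atoms: chlorotriethylsilane CC[Si](Cl)(CC)CC
Why: Silylation masks the C6 hydroxyl as an ether that cannot leave from the later allylchromium reagent (no vinylogous β-elimination) and can be removed by buffered fluoride.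

Step 10
Reactants: 14 (4S,5R,6R)-4,5-epoxy-12-(4-methoxybenzyloxy)-6-(triethylsilyloxy)-7,8-secogermacra-1(10)E,7(11)E,8-triene
Product: 16 (4S,5R,6R)-4,5-epoxy-12-(4-methoxybenzyloxy)-6-(triethylsilyloxy)-7,8-secogermacra-1(10)E,7(11)E-dien-8-ol, via alkylborane 15 (not isolated)
Conditions: 9-BBN (1.3 equiv), THF, 0 → 23 °C; then 30% H2O2, 2 M NaOH, 0 °C
Reagents that add atoms: hydrogen peroxide OO
Why: Brown hydroboration with the bulky 9-BBN should occur only at the monosubstituted C8=C9 terminus of the diene with boron on C8, and oxidation then gives the primary C8 alcohol while the trisubstituted alkenes, the oxirane and both ethers persist.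

Step 11
Reactants: 16 (4S,5R,6R)-4,5-epoxy-12-(4-methoxybenzyloxy)-6-(triethylsilyloxy)-7,8-secogermacra-1(10)E,7(11)E-dien-8-ol
Product: 17 (4S,5R,6R)-4,5-epoxy-6-(triethylsilyloxy)-7,8-secogermacra-1(10)E,7(11)E-diene-8,12-diol
Conditions: DDQ, CH2Cl2–pH 7 buffer (10:1), 0 °C
Reagents that add atoms: none
Why: Oxidative cleavage of the 4-methoxybenzyl ether by DDQ (hydride abstraction, then hydrolysis of the oxocarbenium ion) frees the allylic C12 hydroxyl under buffered conditions that spare the silyl ether, the oxirane and the alkenes.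

Step 12
Reactants: 17 (4S,5R,6R)-4,5-epoxy-6-(triethylsilyloxy)-7,8-secogermacra-1(10)E,7(11)E-diene-8,12-diol
Product: 18 (4S,5R,6R)-12-bromo-4,5-epoxy-6-(triethylsilyloxy)-7,8-secogermacra-1(10)E,7(11)E-dien-8-ol
Conditions: NBS, Me2S, CH2Cl2, −20 → 0 °C
Reagents that add atoms: N-bromosuccinimide O=C1CCC(=O)N1Br
Why: Corey–Kim-type bromination proceeds through alkoxysulfonium salts that bromide displaces only at the allylic carbon, so C12–OH should become the bromide while the saturated C8 alcohol is returned on work-up.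

Step 13
Reactants: 18 (4S,5R,6R)-12-bromo-4,5-epoxy-6-(triethylsilyloxy)-7,8-secogermacra-1(10)E,7(11)E-dien-8-ol
Product: 19 (4S,5R,6R)-12-bromo-4,5-epoxy-6-(triethylsilyloxy)-7,8-secogermacra-1(10)E,7(11)E-dien-8-al
Conditions: Dess–Martin periodinane, pyridine, CH2Cl2, 0 °C; filtered through a short pad and used at once
Reagents that add atoms: none
Why: Dess–Martin oxidation under pyridine buffering should give the β,γ-unsaturated aldehyde without migration of the C1=C10 alkene into conjugation, and the allylic bromide is inert to the oxidant.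

Step 14
Reactants: 19 (4S,5R,6R)-12-bromo-4,5-epoxy-6-(triethylsilyloxy)-7,8-secogermacra-1(10)E,7(11)E-dien-8-al
Product: 21 (1(10)E,4S,5R,6R,7R,8S)-4,5-epoxy-6-(triethylsilyloxy)germacra-1(10),11-dien-8-ol, via allylchromium dichloride 20 (not isolated)
Conditions: CrCl2 (8 equiv), degassed THF, 23 °C; 19 added by syringe pump over 12 h to a final 2 mM
Reagents that add atoms: none
Why: CrCl2 (divalent chromium, two equivalents per C–Br bond) reduces the allylic bromide to the allylchromium dichloride 20 (trivalent chromium), whose γ-carbon C7 adds to the chromium-bound aldehyde carbon C8 through a six-membered chair (Zimmerman–Traxler) transition state with allylic transposition, so that C7=C11 becomes the exocyclic C11=C12 isopropenyl group. The closest known reaction type is the intramolecular Nozaki–Hiyama allylation of aldehydes by allylic bromides, which is used to close medium and large carbocycles, ten-membered germacrane rings included, in the presence of epoxides and silyl ethers. The ten-membered carbocycle, the only ring formed, closes in a 10-exo-trig mode at the aldehyde carbon. C8 (S) and C7 (R) arise together: the E-allylchromium places the C6 branch and the C9 chain equatorial on the chair, which gives the anti relation found in the target, and the face of C7 is expected to be set by C6, because A1,3 strain with the C13 methyl keeps H6 in the allyl plane and the tether then reaches C8 with the C5–C6 bond anti to the forming bond and the silyloxy group outside. The step needs γ- over α-attack (intrinsic to allylchromium reagents), attack on the aldehyde and not on the oxirane (allylchromium reagents of trivalent chromium add only to the aldehyde, and CrCl2 in THF leaves isolated epoxides alone), retention of the C6 oxygen (a silyl ether is a poor leaving group for vinylogous β-elimination) and ring closure over oligomerisation (slow addition at high dilution).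

Step 15
Reactants: 21 (1(10)E,4S,5R,6R,7R,8S)-4,5-epoxy-6-(triethylsilyloxy)germacra-1(10),11-dien-8-ol
Product: 22 (1(10)E,4S,5R,6R,7R,8S)-8-benzoyloxy-4,5-epoxy-6-(triethylsilyloxy)germacra-1(10),11-diene
Conditions: BzCl, DMAP, pyridine, CH2Cl2, 0 → 23 °C
Reagents that add atoms: benzoyl chloride O=C(Cl)c1ccccc1
Why: DMAP-catalysed acylation of the free C8 hydroxyl installs the benzoate with retention while C6 is still silylated.

Step 16
Reactants: 22 (1(10)E,4S,5R,6R,7R,8S)-8-benzoyloxy-4,5-epoxy-6-(triethylsilyloxy)germacra-1(10),11-diene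
Product: 23 (1(10)E,4S,5R,6R,7S,8S)-8-benzoyloxy-4,5-epoxygermacra-1(10),11-dien-6-ol
Conditions: Bu4NF, AcOH (1:1), THF, 0 → 23 °C
Reagents that add atoms: none
Why: Fluoride desilylation buffered with acetic acid removes the triethylsilyl group in a near-neutral medium that should suppress benzoate migration from O8 to O6, Payne rearrangement and acid-induced transannular opening of the oxirane; the descriptor at C7 changes by priority only.

Step 17
Reactants: 23 (1(10)E,4S,5R,6R,7S,8S)-8-benzoyloxy-4,5-epoxygermacra-1(10),11-dien-6-ol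
Product: 24 (1(10)E,4S,5R,6R,7R,8S)-6-acetoxy-8-benzoyloxy-4,5-epoxygermacra-1(10),11-diene
Conditions: Ac2O, DMAP (cat.), pyridine, CH2Cl2, 23 °C
Reagents that add atoms: acetic anhydride CC(=O)OC(C)=O
Why: DMAP-catalysed acetylation of the C6 hydroxyl proceeds with retention under non-acidic conditions.

Step 18
Reactants: 24 (1(10)E,4S,5R,6R,7R,8S)-6-acetoxy-8-benzoyloxy-4,5-epoxygermacra-1(10),11-diene
Product: 25 (1(10)E,4S,5R,6R,7R,8S)-6-acetoxy-8-benzoyloxy-4,5-epoxygermacr-1(10)-ene (CNP0112246.1)
Conditions: H2 (1 atm), RhCl(PPh3)3 (10 mol %), benzene, 23 °C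
Reagents that add atoms: none
Why: Homogeneous hydrogenation with RhCl(PPh3)3 reduces 1,1-disubstituted alkenes far faster than trisubstituted ones, so the isopropenyl group should be saturated while the ring C1=C10 alkene, the oxirane and both esters persist, and no stereocentre is created because C11 then carries two methyl groups.

Compound list
1 | neryl acetate, (2Z)-3,7-dimethylocta-2,6-dien-1-yl acetate | CC(=O)OC/C=C(/C)CCC=C(C)C | starting material
2 | (2Z,6E)-8-hydroxy-3,7-dimethylocta-2,6-dien-1-yl acetate | CC(=O)OC/C=C(/C)CC/C=C(\C)CO | intermediate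
3 | (2Z,6E)-3,7-dimethyl-8-oxoocta-2,6-dien-1-yl acetate | CC(=O)OC/C=C(/C)CC/C=C(\C)C=O | intermediate
4 | (2Z,6E)-3,7-dimethylnona-2,6,8-trien-1-yl acetate | CC(=O)OC/C=C(/C)CC/C=C(\C)C=C | intermediate
5 | (2Z,6E)-3,7-dimethylnona-2,6,8-trien-1-ol | OC/C=C(/C)CC/C=C(\C)C=C | intermediate
6 | [(2R,3S)-3-methyl-3-[(3E)-4-methylhexa-3,5-dien-1-yl]oxiran-2-yl]methanol | OC[C@@H]1[C@@](CC/C=C(\C)C=C)(C)O1 | intermediate
7 | (2S,3S)-3-methyl-3-[(3E)-4-methylhexa-3,5-dien-1-yl]oxirane-2-carbaldehyde | O=C[C@@H]1[C@@](CC/C=C(\C)C=C)(C)O1 | intermediate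
8 | prop-2-yn-1-ol (propargyl alcohol) | C#CCO | starting material
9 | alkenylalane, dimethylaluminium alkoxide of (E)-3-(dimethylalumanyl)-2-methylprop-2-en-1-ol | C[Al](C)/C=C(\C)CO[Al](C)C | intermediate
10 | (E)-3-iodo-2-methylprop-2-en-1-ol | OC/C(C)=C/I | intermediate
11 | 1-{[(2E)-3-iodo-2-methylprop-2-en-1-yl]oxymethyl}-4-methoxybenzene | COc1ccc(COC/C(C)=C/I)cc1 | intermediate
12 | vinyllithium, [(1E)-3-(4-methoxybenzyloxy)-2-methylprop-1-en-1-yl]lithium | COc1ccc(COC/C(C)=C/[Li])cc1 | intermediate
13 | (4S,5R,6R)-4,5-epoxy-12-(4-methoxybenzyloxy)-7,8-secogermacra-1(10)E,7(11)E,8-trien-6-ol | O[C@H](/C=C(\C)COCc1ccc(OC)cc1)[C@@H]1[C@@](CC/C=C(\C)C=C)(C)O1 | intermediate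
14 | (4S,5R,6R)-4,5-epoxy-12-(4-methoxybenzyloxy)-6-(triethylsilyloxy)-7,8-secogermacra-1(10)E,7(11)E,8-triene | CC[Si](CC)(CC)O[C@H](/C=C(\C)COCc1ccc(OC)cc1)[C@@H]1[C@@](CC/C=C(\C)C=C)(C)O1 | intermediate
15 | alkylborane, B-(C8)-alkyl-9-borabicyclo[3.3.1]nonane from 14 | CC[Si](CC)(CC)O[C@H](/C=C(\C)COCc1ccc(OC)cc1)[C@@H]1[C@@](CC/C=C(\C)CCB2C3CCCC2CCC3)(C)O1 | intermediate
16 | (4S,5R,6R)-4,5-epoxy-12-(4-methoxybenzyloxy)-6-(triethylsilyloxy)-7,8-secogermacra-1(10)E,7(11)E-dien-8-ol | CC[Si](CC)(CC)O[C@H](/C=C(\C)COCc1ccc(OC)cc1)[C@@H]1[C@@](CC/C=C(\C)CCO)(C)O1 | intermediate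
17 | (4S,5R,6R)-4,5-epoxy-6-(triethylsilyloxy)-7,8-secogermacra-1(10)E,7(11)E-diene-8,12-diol | CC[Si](CC)(CC)O[C@H](/C=C(\C)CO)[C@@H]1[C@@](CC/C=C(\C)CCO)(C)O1 | intermediate
18 | (4S,5R,6R)-12-bromo-4,5-epoxy-6-(triethylsilyloxy)-7,8-secogermacra-1(10)E,7(11)E-dien-8-ol | CC[Si](CC)(CC)O[C@H](/C=C(\C)CBr)[C@@H]1[C@@](CC/C=C(\C)CCO)(C)O1 | intermediate
19 | (4S,5R,6R)-12-bromo-4,5-epoxy-6-(triethylsilyloxy)-7,8-secogermacra-1(10)E,7(11)E-dien-8-al | CC[Si](CC)(CC)O[C@H](/C=C(\C)CBr)[C@@H]1[C@@](CC/C=C(\C)CC=O)(C)O1 | intermediate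
20 | allylchromium dichloride (trivalent chromium) at C12 derived from 19 | CC[Si](CC)(CC)O[C@H](/C=C(\C)C[Cr](Cl)Cl)[C@@H]1[C@@](CC/C=C(\C)CC=O)(C)O1 | intermediate
21 | (1(10)E,4S,5R,6R,7R,8S)-4,5-epoxy-6-(triethylsilyloxy)germacra-1(10),11-dien-8-ol | CC[Si](CC)(CC)O[C@@H]1[C@H](C(C)=C)[C@@H](O)C/C(C)=C/CC[C@]2(C)O[C@H]12 | intermediate
22 | (1(10)E,4S,5R,6R,7R,8S)-8-benzoyloxy-4,5-epoxy-6-(triethylsilyloxy)germacra-1(10),11-diene | CC[Si](CC)(CC)O[C@@H]1[C@H](C(C)=C)[C@@H](OC(=O)c2ccccc2)C/C(C)=C/CC[C@]2(C)O[C@H]12 | intermediate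
23 | (1(10)E,4S,5R,6R,7S,8S)-8-benzoyloxy-4,5-epoxygermacra-1(10),11-dien-6-ol | O[C@@H]1[C@H](C(C)=C)[C@@H](OC(=O)c2ccccc2)C/C(C)=C/CC[C@]2(C)O[C@H]12 | intermediate
24 | (1(10)E,4S,5R,6R,7R,8S)-6-acetoxy-8-benzoyloxy-4,5-epoxygermacra-1(10),11-diene | CC(=O)O[C@@H]1[C@H](C(C)=C)[C@@H](OC(=O)c2ccccc2)C/C(C)=C/CC[C@]2(C)O[C@H]12 | intermediate
25 | (1(10)E,4S,5R,6R,7R,8S)-6-acetoxy-8-benzoyloxy-4,5-epoxygermacr-1(10)-ene, CNP0112246.1 | CC(=O)O[C@@H]1[C@H](C(C)C)[C@@H](OC(=O)c2ccccc2)C/C(C)=C/CC[C@]2(C)O[C@H]12 | target

Total step count: 18. Longest linear sequence: 16 steps from neryl acetate (steps 1–5 and 8–18); the vinyl iodide branch (steps 6–7) has 2 steps.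

Steps most likely to fail

1. Step 14. What may go wrong: the chair-controlled anti relation may be lost during ring closure, because the strained ten-membered transition state can force the C9 chain axial or let a Z-allylchromium react, so that the carbinol centre C8 is formed with the opposite configuration; intermolecular allylation may also compete. The face of C7 relative to C6 is the second uncertainty of this step, argued above from allylic strain only, and this fallback does not correct it. The fallback sets out from 19 and returns at 22. The ring closure is run as before, and the syn adduct, (1(10)E,4S,5R,6R,7R,8R)-4,5-epoxy-6-(triethylsilyloxy)germacra-1(10),11-dien-8-ol F1, is carried on. It is not acylated with retention but esterified with inversion by a Mitsunobu reaction (benzoic acid, PPh3, diisopropyl azodicarboxylate, toluene, 0 → 23 °C), which corrects C8 and installs the benzoate in one operation to give 22.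

2. Step 8. What may go wrong: poor facial selectivity of the carbonyl addition (lithium chelation between carbonyl and oxirane oxygen competing with the Felkin–Anh mode) and opening of the oxirane by the organolithium. The fallback sets out from 13 as obtained, whatever its composition at C6, and returns at 13; the stereocentre is set by reduction instead of addition. Oxidation with Dess–Martin periodinane and pyridine gives the epoxy enone (4S,5S)-4,5-epoxy-12-(4-methoxybenzyloxy)-7,8-secogermacra-1(10)E,7(11)E,8-trien-6-one F2. Reduction with Zn(BH4)2 in Et2O at −20 °C follows: zinc chelation between the carbonyl and oxirane oxygens should direct hydride (1,2-reduction) to the face flanked by the oxirane hydrogen and give the anti (6R) alcohol 13.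

3. Step 12. What may go wrong: the halogenation does not stay at the allylic hydroxyl (capture of the C8 hydroxyl as bromide or methylthiomethyl ether, or allylic transposition). The fallback sets out from 14 and returns at 18; the order of events is changed so that no choice between two hydroxyls is needed. DDQ cleavage of the 4-methoxybenzyl ether of 14 gives, with the diene intact, (4S,5R,6R)-4,5-epoxy-6-(triethylsilyloxy)-7,8-secogermacra-1(10)E,7(11)E,8-trien-12-ol F3. Appel bromination (CBr4, PPh3, CH2Cl2, 0 °C) gives (4S,5R,6R)-12-bromo-4,5-epoxy-6-(triethylsilyloxy)-7,8-secogermacra-1(10)E,7(11)E,8-triene F4. Hydroboration of the diene terminus with 9-BBN gives the B-(C8)-alkyl-9-borabicyclo[3.3.1]nonane F5, which is not isolated, and mild oxidation with NaBO3·4H2O then gives 18.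

Further compounds
F1 | step 14 | (1(10)E,4S,5R,6R,7R,8R)-4,5-epoxy-6-(triethylsilyloxy)germacra-1(10),11-dien-8-ol | CC[Si](CC)(CC)O[C@@H]1[C@H](C(C)=C)[C@H](O)C/C(C)=C/CC[C@]2(C)O[C@H]12
F2 | step 8 | (4S,5S)-4,5-epoxy-12-(4-methoxybenzyloxy)-7,8-secogermacra-1(10)E,7(11)E,8-trien-6-one | O=C(/C=C(\C)COCc1ccc(OC)cc1)[C@@H]1[C@@](CC/C=C(\C)C=C)(C)O1
F3 | step 12 | (4S,5R,6R)-4,5-epoxy-6-(triethylsilyloxy)-7,8-secogermacra-1(10)E,7(11)E,8-trien-12-ol | CC[Si](CC)(CC)O[C@H](/C=C(\C)CO)[C@@H]1[C@@](CC/C=C(\C)C=C)(C)O1
F4 | step 12 | (4S,5R,6R)-12-bromo-4,5-epoxy-6-(triethylsilyloxy)-7,8-secogermacra-1(10)E,7(11)E,8-triene | CC[Si](CC)(CC)O[C@H](/C=C(\C)CBr)[C@@H]1[C@@](CC/C=C(\C)C=C)(C)O1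
F5 | step 12 | B-(C8)-alkyl-9-borabicyclo[3.3.1]nonane from F4 | CC[Si](CC)(CC)O[C@H](/C=C(\C)CBr)[C@@H]1[C@@](CC/C=C(\C)CCB2C3CCCC2CCC3)(C)O1
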